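**Plan**

- Retrosynthesis: the two ketones go back to silyl-protected (S)-carbinols and C3–H/C3'–H to phenols. The ring bonds C2–C3 and C2'–C3' are then cut together, which unfolds each benzene ring into a 4-alkenyl-2,3,4-trimethoxycyclobutenone. The two diene–ring bonds lead back to dimethyl squarate, and the axis bond C1–C1' to a 1,3-diyne made from two C5 alkynol units.
- Enabling feature: in ring A and ring B the contiguous methoxy carbons C4, C5 and C6 beside the axis carbon C1 carry the oxygens of a squarate ester plus one methylated carbinol. C2–C1–C1'–C2' is the core of a 2,3-disubstituted buta-1,3-diene, so the hindered axis exists before either ring does.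
- Forward: alkyne homocoupling (axis bond), twofold inner hydrostannation, dilithiation and addition to two squarates (chain joined), then one thermolysis closes ring A and ring B in turn.
- End game: the C3 and C3' phenols, the only free hydroxyls, are removed through their triflates; desilylation and oxidation finish.
- Stereochemistry: the target has no stereocentre. The (S)-centres come from the alkynol, only keep the intermediates uniform, and are erased in the last step. The alkene geometry needed for ring closure comes from syn-hydrostannation.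

Key step: step 5

Remark: the target is drawn without axial configuration, so the axis is not controlled and 12–16 are expected as atropisomer mixtures; the ring-carbinol diastereomers of 7–11 all converge in step 5.

**Route**

Step 1
Reactants: 1 (S)-pent-4-yn-2-ol
Product: 2 tert-butyldimethyl{[(2S)-pent-4-yn-2-yl]oxy}silane
Conditions: TBSCl, imidazole, DMF, 0 °C → rt
Reagents that add atoms: tert-butyldimethylsilyl chloride, CC(C)(C)[Si](C)(C)Cl
Why: Imidazole-promoted silylation of a secondary alcohol masks the carbinol that later becomes the ketone and leaves the (S)-centre untouched.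

Step 2
Reactants: 2 tert-butyldimethyl{[(2S)-pent-4-yn-2-yl]oxy}silane (two molecules)
Product: 3 (2S,9S)-2,9-bis(tert-butyldimethylsilyloxy)deca-4,6-diyne
Conditions: CuCl (10 mol%), TMEDA, O2 (1 atm), acetone, rt
Reagents that add atoms: none
Why: Glaser–Hay oxidative homocoupling of the terminal alkyne forms the future C1–C1' axis bond without touching the silyl ethers or the (S)-centres.

Step 3
Reactants: 3 (2S,9S)-2,9-bis(tert-butyldimethylsilyloxy)deca-4,6-diyne
Product: 4 (2S,4E,6E,9S)-2,9-bis(tert-butyldimethylsilyloxy)-5,6-bis(tributylstannyl)deca-4,6-diene (both tins on the inner carbons, each cis to its vinylic hydrogen)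
Conditions: Bu3SnH (2.6 equiv, slow addition), PdCl2(PPh3)2 (5 mol%), THF, 0 °C → rt
Reagents that add atoms: tributyltin hydride (two molecules), CCCC[SnH](CCCC)CCCC
Why: Palladium-catalysed syn-hydrostannation of a conjugated diyne places tin on the inner alkyne carbon, and in the resulting stannyl enyne the alkyl group cis to the remaining alkyne should again steer tin to the carbon next to the alkene, so two syn additions are expected to give the inner,inner-distannane.

Step 4
Reactants: 4 (2S,4E,6E,9S)-2,9-bis(tert-butyldimethylsilyloxy)-5,6-bis(tributylstannyl)deca-4,6-diene; 5 dimethyl squarate (two molecules)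
Product: 8 4,4'-[(2S,4E,6E,9S)-2,9-bis(tert-butyldimethylsilyloxy)deca-4,6-diene-5,6-diyl]bis(2,3,4-trimethoxycyclobut-2-en-1-one) (diastereomer mixture at the two ring C4 centres), via dilithiodiene 6 (not isolated), via bis(lithium alkoxide) 7 (not isolated)
Conditions: n-BuLi (2.2 equiv), THF, −78 → −40 °C; cannula transfer into 5 (3 equiv), THF, −78 °C; MeOTf (5 equiv), −78 → 0 °C
Reagents that add atoms: methyl trifluoromethanesulfonate, COS(=O)(=O)C(F)(F)F
Why: Tin–lithium exchange of alkenylstannanes proceeds with retention, alkenyllithiums add 1,2 to one carbonyl of dimethyl squarate at −78 °C, and the lithium alkoxides are O-methylated in the flask by methyl triflate; inverse addition to excess squarate keeps each lithium on its own squarate, and the two new quaternary centres need no control because step 5 removes them.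

Step 5
Reactants: 8 4,4'-[(2S,4E,6E,9S)-2,9-bis(tert-butyldimethylsilyloxy)deca-4,6-diene-5,6-diyl]bis(2,3,4-trimethoxycyclobut-2-en-1-one)
Product: 12 2,2'-bis[(2S)-2-(tert-butyldimethylsilyloxy)propyl]-4,4',5,5',6,6'-hexamethoxybiphenyl-3,3'-diol, via first dienylketene 9 (not isolated), via half-annulated phenol cyclobutenone 10 (not isolated), via second dienylketene 11 (not isolated)
Conditions: degassed p-xylene (about 0.005 M), 138 °C, argon
Reagents that add atoms: none
Why: Each cyclobutenone opens by thermal conrotatory 4π cleavage of its C(=O)–C(OMe)(alkenyl) bond to a dienylketene (9, later 11), whose ketene carbon (future C3 or C3') bonds to the alkene terminus (future C2 or C2') in a disrotatory 6π-electrocyclisation, and a proton shift turns the cyclohexadienone into the phenol. This is the Moore rearrangement, the known thermal ring expansion of squarate-derived 4-alkenyl-4-alkoxycyclobutenones to para-alkoxyphenols, here asked to run at both ends of one diene. Ring A and ring B are each closed as six-membered carbocycles by 6π-electrocyclisation of a dienylketene, one after the other through 10. No stereocentre is created, the ring carbinol centres of 8 disappear (so all its diastereomers converge) and the new biaryl axis is not controlled. The step needs torquoselective ring opening with the alkenyl group turning inward toward the ketene, which the 4-methoxy donor secures by rotating outward, and it needs the vinylic hydrogen rather than the side chain to face the ketene, which the syn-hydrostannation geometry provides. In 10 the aryl group on the alkene has no free ortho position, so only the alkene can capture the second ketene, and high dilution should keep the new phenol from adding to it.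

Step 6
Reactants: 12 2,2'-bis[(2S)-2-(tert-butyldimethylsilyloxy)propyl]-4,4',5,5',6,6'-hexamethoxybiphenyl-3,3'-diol
Product: 13 2,2'-bis[(2S)-2-(tert-butyldimethylsilyloxy)propyl]-4,4',5,5',6,6'-hexamethoxybiphenyl-3,3'-diyl bis(trifluoromethanesulfonate)
Conditions: Tf2O, pyridine, CH2Cl2, 0 °C → rt
Reagents that add atoms: trifluoromethanesulfonic anhydride, O=S(=O)(OS(=O)(=O)C(F)(F)F)C(F)(F)F
Why: Sulfonylation of the only free hydroxyls (the C3 and C3' phenols) turns the two unwanted oxygens into leaving groups while silyl and methyl ethers stay inert.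

Step 7
Reactants: 13 2,2'-bis[(2S)-2-(tert-butyldimethylsilyloxy)propyl]-4,4',5,5',6,6'-hexamethoxybiphenyl-3,3'-diyl bis(trifluoromethanesulfonate)
Product: 14 2,2'-bis[(2S)-2-(tert-butyldimethylsilyloxy)propyl]-4,4',5,5',6,6'-hexamethoxybiphenyl
Conditions: Pd(OAc)2 (10 mol%), 1,3-bis(diphenylphosphino)propane, Et3N, HCO2H, DMF, 80 °C
Reagents that add atoms: none
Why: Palladium-catalysed formate reduction of aryl triflates (oxidative addition to zerovalent palladium, formate-for-triflate exchange, loss of CO2, reductive elimination of C–H) replaces C3–O and C3'–O by C–H, and the bidentate phosphine helps with the hindered, electron-rich triflates.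

Step 8
Reactants: 14 2,2'-bis[(2S)-2-(tert-butyldimethylsilyloxy)propyl]-4,4',5,5',6,6'-hexamethoxybiphenyl
Product: 15 (2S,2'S)-1,1'-(4,4',5,5',6,6'-hexamethoxybiphenyl-2,2'-diyl)di(propan-2-ol)
Conditions: HF·pyridine, THF, 0 °C → rt
Reagents that add atoms: none
Why: Fluoride-driven cleavage of the two secondary silyl ethers frees the carbinols while the aryl methyl ethers are untouched.

Step 9
Reactants: 15 (2S,2'S)-1,1'-(4,4',5,5',6,6'-hexamethoxybiphenyl-2,2'-diyl)di(propan-2-ol)
Product: 16 1,1'-(4,4',5,5',6,6'-hexamethoxybiphenyl-2,2'-diyl)di(propan-2-one) (CNP0079270.0)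
Conditions: Dess–Martin periodinane, CH2Cl2, rt
Reagents that add atoms: none
Why: Dess–Martin oxidation converts both secondary alcohols into the methyl ketones under neutral conditions that spare the benzylic methylene groups, and it erases the auxiliary (S)-centres.

**Compound list**

1 | (S)-pent-4-yn-2-ol | C#CC[C@H](C)O | starting material
2 | tert-butyldimethyl{[(2S)-pent-4-yn-2-yl]oxy}silane | C#CC[C@H](C)O[Si](C)(C)C(C)(C)C | intermediate
3 | (2S,9S)-2,9-bis(tert-butyldimethylsilyloxy)deca-4,6-diyne | C[C@H](O[Si](C)(C)C(C)(C)C)CC#CC#CC[C@H](C)O[Si](C)(C)C(C)(C)C | intermediate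
4 | (2S,4E,6E,9S)-2,9-bis(tert-butyldimethylsilyloxy)-5,6-bis(tributylstannyl)deca-4,6-diene | CCCC[Sn](CCCC)(CCCC)/C(=C/C[C@H](C)O[Si](C)(C)C(C)(C)C)C(=C/C[C@H](C)O[Si](C)(C)C(C)(C)C)\[Sn](CCCC)(CCCC)CCCC | intermediate
5 | dimethyl squarate (3,4-dimethoxycyclobut-3-ene-1,2-dione) | COC1=C(OC)C(=O)C1=O | starting material
6 | (2S,4Z,6Z,9S)-2,9-bis(tert-butyldimethylsilyloxy)-5,6-dilithiodeca-4,6-diene (not isolated) | [Li]/C(=C/C[C@H](C)O[Si](C)(C)C(C)(C)C)C(=C/C[C@H](C)O[Si](C)(C)C(C)(C)C)\[Li] | intermediate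
7 | dilithium bis-alkoxide from addition of 6 to two molecules of 5 (not isolated) | COC1=C(OC)C(O[Li])(C1=O)/C(=C/C[C@H](C)O[Si](C)(C)C(C)(C)C)C(=C/C[C@H](C)O[Si](C)(C)C(C)(C)C)\C1(O[Li])C(OC)=C(OC)C1=O | intermediate
8 | 4,4'-[(2S,4E,6E,9S)-2,9-bis(tert-butyldimethylsilyloxy)deca-4,6-diene-5,6-diyl]bis(2,3,4-trimethoxycyclobut-2-en-1-one), diastereomer mixture at the ring C4 centres | COC1=C(OC)C(OC)(C1=O)/C(=C/C[C@H](C)O[Si](C)(C)C(C)(C)C)C(=C/C[C@H](C)O[Si](C)(C)C(C)(C)C)\C1(OC)C(OC)=C(OC)C1=O | intermediate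
9 | dienylketene from opening of one four-membered ring of 8, ketene arm cis to the diene carbon, second cyclobutenone intact (not isolated) | O=C=C(OC)/C(OC)=C(OC)\C(=C\C[C@H](C)O[Si](C)(C)C(C)(C)C)C(=C/C[C@H](C)O[Si](C)(C)C(C)(C)C)\C1(OC)C(OC)=C(OC)C1=O | intermediate
10 | 4-{(1E,4S)-4-(tert-butyldimethylsilyloxy)-1-[3-hydroxy-4,5,6-trimethoxy-2-((2S)-2-(tert-butyldimethylsilyloxy)propyl)phenyl]pent-1-en-1-yl}-2,3,4-trimethoxycyclobut-2-en-1-one, ring A closed (not isolated) | COc1c(OC)c(O)c(C[C@H](C)O[Si](C)(C)C(C)(C)C)c(c1OC)/C(=C\C[C@H](C)O[Si](C)(C)C(C)(C)C)C1(OC)C(OC)=C(OC)C1=O | intermediate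
11 | dienylketene from opening of the four-membered ring of 10 (not isolated) | COc1c(OC)c(O)c(C[C@H](C)O[Si](C)(C)C(C)(C)C)c(c1OC)/C(=C\C[C@H](C)O[Si](C)(C)C(C)(C)C)/C(OC)=C(OC)\C(OC)=C=O | intermediate
12 | 2,2'-bis[(2S)-2-(tert-butyldimethylsilyloxy)propyl]-4,4',5,5',6,6'-hexamethoxybiphenyl-3,3'-diol | COc1c(OC)c(O)c(C[C@H](C)O[Si](C)(C)C(C)(C)C)c(-c2c(C[C@H](C)O[Si](C)(C)C(C)(C)C)c(O)c(OC)c(OC)c2OC)c1OC | intermediate
13 | 2,2'-bis[(2S)-2-(tert-butyldimethylsilyloxy)propyl]-4,4',5,5',6,6'-hexamethoxybiphenyl-3,3'-diyl bis(trifluoromethanesulfonate) | COc1c(OC)c(OS(=O)(=O)C(F)(F)F)c(C[C@H](C)O[Si](C)(C)C(C)(C)C)c(-c2c(C[C@H](C)O[Si](C)(C)C(C)(C)C)c(OS(=O)(=O)C(F)(F)F)c(OC)c(OC)c2OC)c1OC | intermediate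
14 | 2,2'-bis[(2S)-2-(tert-butyldimethylsilyloxy)propyl]-4,4',5,5',6,6'-hexamethoxybiphenyl | COc1cc(C[C@H](C)O[Si](C)(C)C(C)(C)C)c(-c2c(C[C@H](C)O[Si](C)(C)C(C)(C)C)cc(OC)c(OC)c2OC)c(OC)c1OC | intermediate
15 | (2S,2'S)-1,1'-(4,4',5,5',6,6'-hexamethoxybiphenyl-2,2'-diyl)di(propan-2-ol) | COc1cc(C[C@H](C)O)c(-c2c(C[C@H](C)O)cc(OC)c(OC)c2OC)c(OC)c1OC | intermediate
16 | 1,1'-(4,4',5,5',6,6'-hexamethoxybiphenyl-2,2'-diyl)di(propan-2-one) | COc1cc(CC(C)=O)c(-c2c(CC(C)=O)cc(OC)c(OC)c2OC)c(OC)c1OC | target

**Step count and risks**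

Total steps: 9. Longest linear sequence: 9 steps (1 → 16).

Steps most likely to fail:

Step 5. After ring A has formed, the second dienylketene may close too slowly at the crowded, aryl-substituted alkene and be diverted by acylation of the new phenol or by ketene dimerisation, so that half-annulated or oligomeric material accumulates. The fallback sets out from 2 (with 5) and comes back at 13; it makes each ring separately and the axis by copper coupling. Hydrozirconation of 2 with Cp2Zr(H)Cl and iodinolysis (I2) should give tert-butyl{[(2S,4E)-5-iodopent-4-en-2-yl]oxy}dimethylsilane F1. Iodine–lithium exchange (t-BuLi, Et2O, −78 °C), addition to 5 and MeOTf should give 4-[(1E,4S)-4-(tert-butyldimethylsilyloxy)pent-1-en-1-yl]-2,3,4-trimethoxycyclobut-2-en-1-one F2. Its single ring expansion (toluene, 110 °C) should give 2,3,4-trimethoxy-6-[(2S)-2-(tert-butyldimethylsilyloxy)propyl]phenol F3. Triflation (Tf2O, pyridine) should give the aryl triflate F4, and iodination of the only free ring position (N-iodosuccinimide, catalytic CF3CO2H, MeCN) the iodo triflate F5. Ullmann homocoupling (Cu powder, DMF, 130 °C) should then deliver 13.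

Step 4. The second tin–lithium exchange may stay incomplete, or an alkenyllithium may add to a cyclobutenone alkoxide that has already formed, giving over-addition and oligomers; the two hindered alkoxides may also be methylated only in part. The fallback sets out from 4 (with 5) and comes back at 12; it uses only monolithium reagents and closes the rings one at a time. One equivalent of n-BuLi should exchange a single tin, as is established for 2,3-distannyl dienes; addition to 5 and MeOTf should give the stannyl diene monocyclobutenone F6. Thermolysis (toluene, 110 °C) should close ring A to the stannylalkenyl phenol F7, and benzylation (BnBr, K2CO3, DMF) should give its benzyl ether F8. The second exchange (n-BuLi, −78 °C), 5 and MeOTf should give the aryl alkenyl cyclobutenone F9. A second single ring expansion should give the mono-benzylated biaryl F10, and hydrogenolysis (H2, Pd/C, EtOAc) should return 12.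

Step 3. The second hydrostannation may stall at the stannyl enyne or, for steric reasons, place tin on the outer carbon, while dehydrogenative coupling of the hydride to hexabutylditin uses up the reagent. The fallback sets out from 3 (with 5) and comes back at 12; it relies only on the well-established mono-addition to a 1,3-diyne. One equivalent of Bu3SnH with PdCl2(PPh3)2 should give the stannyl enyne F11. Tin–lithium exchange, addition to 5 and MeOTf should give the enynyl cyclobutenone F12, whose ring expansion (toluene, 110 °C) should give the alkynyl phenol F13. Silylation (TBSCl, imidazole, DMF) should give the aryl silyl ether F14. Hydrostannation of this di-ortho-substituted aryl alkyne, where ortho substituents direct tin to the aryl-bearing carbon, should give the alkenylstannane F15. Exchange, 5 and MeOTf should give the cyclobutenone F16, and thermolysis the mono-silylated biaryl phenol F17. K2CO3 in MeOH should cleave only the aryl silyl ether and return 12.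

**Further compounds**

F1 | step 5 | tert-butyl{[(2S,4E)-5-iodopent-4-en-2-yl]oxy}dimethylsilane | I/C=C/C[C@H](C)O[Si](C)(C)C(C)(C)C
F2 | step 5 | 4-[(1E,4S)-4-(tert-butyldimethylsilyloxy)pent-1-en-1-yl]-2,3,4-trimethoxycyclobut-2-en-1-one | COC1=C(OC)C(OC)(/C=C/C[C@H](C)O[Si](C)(C)C(C)(C)C)C1=O
F3 | step 5 | 2,3,4-trimethoxy-6-[(2S)-2-(tert-butyldimethylsilyloxy)propyl]phenol | COc1cc(C[C@H](C)O[Si](C)(C)C(C)(C)C)c(O)c(OC)c1OC
F4 | step 5 | 2,3,4-trimethoxy-6-[(2S)-2-(tert-butyldimethylsilyloxy)propyl]phenyl trifluoromethanesulfonate | COc1cc(C[C@H](C)O[Si](C)(C)C(C)(C)C)c(OS(=O)(=O)C(F)(F)F)c(OC)c1OC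
F5 | step 5 | 5-iodo-2,3,4-trimethoxy-6-[(2S)-2-(tert-butyldimethylsilyloxy)propyl]phenyl trifluoromethanesulfonate | COc1c(I)c(C[C@H](C)O[Si](C)(C)C(C)(C)C)c(OS(=O)(=O)C(F)(F)F)c(OC)c1OC
F6 | step 4 | 4-[(2S,4Z,6E,9S)-2,9-bis(tert-butyldimethylsilyloxy)-6-(tributylstannyl)deca-4,6-dien-5-yl]-2,3,4-trimethoxycyclobut-2-en-1-one | COC1=C(OC)C(OC)(C1=O)/C(=C/C[C@H](C)O[Si](C)(C)C(C)(C)C)C(=C/C[C@H](C)O[Si](C)(C)C(C)(C)C)\[Sn](CCCC)(CCCC)CCCC
F7 | step 4 | 2,3,4-trimethoxy-6-[(2S)-2-(tert-butyldimethylsilyloxy)propyl]-5-[(1E,4S)-4-(tert-butyldimethylsilyloxy)-1-(tributylstannyl)pent-1-en-1-yl]phenol | COc1c(OC)c(O)c(C[C@H](C)O[Si](C)(C)C(C)(C)C)c(c1OC)/C(=C\C[C@H](C)O[Si](C)(C)C(C)(C)C)[Sn](CCCC)(CCCC)CCCC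
F8 | step 4 | benzyl ether of F7 | COc1c(OC)c(OCc2ccccc2)c(C[C@H](C)O[Si](C)(C)C(C)(C)C)c(c1OC)/C(=C\C[C@H](C)O[Si](C)(C)C(C)(C)C)[Sn](CCCC)(CCCC)CCCC
F9 | step 4 | 4-{(1E,4S)-1-[3-(benzyloxy)-4,5,6-trimethoxy-2-((2S)-2-(tert-butyldimethylsilyloxy)propyl)phenyl]-4-(tert-butyldimethylsilyloxy)pent-1-en-1-yl}-2,3,4-trimethoxycyclobut-2-en-1-one | COc1c(OC)c(OCc2ccccc2)c(C[C@H](C)O[Si](C)(C)C(C)(C)C)c(c1OC)/C(=C\C[C@H](C)O[Si](C)(C)C(C)(C)C)C1(OC)C(OC)=C(OC)C1=O
F10 | step 4 | 3'-(benzyloxy)-2,2'-bis[(2S)-2-(tert-butyldimethylsilyloxy)propyl]-4,4',5,5',6,6'-hexamethoxybiphenyl-3-ol | COc1c(OC)c(OCc2ccccc2)c(C[C@H](C)O[Si](C)(C)C(C)(C)C)c(-c2c(C[C@H](C)O[Si](C)(C)C(C)(C)C)c(O)c(OC)c(OC)c2OC)c1OC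
F11 | step 3 | (2S,4E,9S)-2,9-bis(tert-butyldimethylsilyloxy)-5-(tributylstannyl)dec-4-en-6-yne | CCCC[Sn](CCCC)(CCCC)/C(=C/C[C@H](C)O[Si](C)(C)C(C)(C)C)C#CC[C@H](C)O[Si](C)(C)C(C)(C)C
F12 | step 3 | 4-[(2S,4E,9S)-2,9-bis(tert-butyldimethylsilyloxy)dec-4-en-6-yn-5-yl]-2,3,4-trimethoxycyclobut-2-en-1-one | COC1=C(OC)C(OC)(C1=O)/C(=C/C[C@H](C)O[Si](C)(C)C(C)(C)C)C#CC[C@H](C)O[Si](C)(C)C(C)(C)C
F13 | step 3 | 2,3,4-trimethoxy-6-[(2S)-2-(tert-butyldimethylsilyloxy)propyl]-5-[(4S)-4-(tert-butyldimethylsilyloxy)pent-1-yn-1-yl]phenol | COc1c(OC)c(O)c(C[C@H](C)O[Si](C)(C)C(C)(C)C)c(C#CC[C@H](C)O[Si](C)(C)C(C)(C)C)c1OC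
F14 | step 3 | aryl tert-butyldimethylsilyl ether of F13 | COc1c(OC)c(O[Si](C)(C)C(C)(C)C)c(C[C@H](C)O[Si](C)(C)C(C)(C)C)c(C#CC[C@H](C)O[Si](C)(C)C(C)(C)C)c1OC
F15 | step 3 | aryl silyl ether bearing the (1E,4S)-4-(tert-butyldimethylsilyloxy)-1-(tributylstannyl)pent-1-en-1-yl group at the former alkyne position | COc1c(OC)c(O[Si](C)(C)C(C)(C)C)c(C[C@H](C)O[Si](C)(C)C(C)(C)C)c(c1OC)/C(=C\C[C@H](C)O[Si](C)(C)C(C)(C)C)[Sn](CCCC)(CCCC)CCCC
F16 | step 3 | 2,3,4-trimethoxycyclobut-2-en-1-one carrying at C4 the (1E)-alkenyl group of F15 in place of tin | COc1c(OC)c(O[Si](C)(C)C(C)(C)C)c(C[C@H](C)O[Si](C)(C)C(C)(C)C)c(c1OC)/C(=C\C[C@H](C)O[Si](C)(C)C(C)(C)C)C1(OC)C(OC)=C(OC)C1=O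
F17 | step 3 | 3'-(tert-butyldimethylsilyloxy)-2,2'-bis[(2S)-2-(tert-butyldimethylsilyloxy)propyl]-4,4',5,5',6,6'-hexamethoxybiphenyl-3-ol | COc1c(OC)c(O[Si](C)(C)C(C)(C)C)c(C[C@H](C)O[Si](C)(C)C(C)(C)C)c(-c2c(C[C@H](C)O[Si](C)(C)C(C)(C)C)c(O)c(OC)c(OC)c2OC)c1OC
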